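**Assumption:** the SMILES is read as R at the lactone carbon, E at the methyl-bearing alkene, and CH2OH cis to the lactone-bearing CH2 at the other alkene (Z by CIP). The 1-ethoxyethyl (EE) acetals are carried as inconsequential epimer mixtures.

## Retrosynthetic overview

1. Target ⇐ bis-EE ether 20 ⇐ butenolide closure (Bestmann ylide) on α-ketol 19 ⇐ Weinreb amide 18 + LiCH2OEE.
2. 18 ⇐ B-alkyl Suzuki–Miyaura union of C14 vinyl iodide 10 with the 9-BBN adduct of dienyl Weinreb amide 17.
3. 10 ⇐ Zr-catalysed carboalumination/iodination of alkyne 9 ⇐ Negishi coupling of enol triflate 4 with a homopropargylzinc ⇐ 2-methylcyclohexanone.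
4. 17 ⇐ Cu-catalysed opening of methyl (R)-glycidate (source of the stereocentre) by the (Z)-dienyl metal from anti-carbomagnesiation of propargyl alcohol.
5. Rings: the cyclohexene is bought as 2-methylcyclohexanone and only refunctionalised; the butenolide is the only ring formed, in the penultimate step.

## Left fragment (vinyl iodide 10)

**Step 1**
Reactants: 1, 2-methylcyclohexanone (racemic)
Product: 2, 2,6-dimethylcyclohexanone (cis/trans mixture)
Conditions: LDA, THF, −78 °C; MeI, −78 → 0 °C
Reagents that add atoms: iodomethane, CI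
Why: Kinetic enolate alkylation at the less substituted α-carbon; regio- and stereochemistry are immaterial because any 2,2-isomer also converges on 3 in step 2.

**Step 2**
Reactants: 2, 2,6-dimethylcyclohexanone
Product: 3, 2,2,6-trimethylcyclohexanone (racemic)
Conditions: LDA, THF, 0 °C; MeI, DMPU, 0 °C → rt
Reagents that add atoms: iodomethane, CI
Why: Enolate alkylation of a ketone whose two α-positions are equivalent, so only one trimethyl ketone can form.

**Step 3**
Reactants: 3, 2,2,6-trimethylcyclohexanone
Product: 4, 2,6,6-trimethylcyclohex-1-en-1-yl trifluoromethanesulfonate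
Conditions: LDA, THF, −78 → 0 °C; PhNTf2, 0 °C → rt
Reagents that add atoms: N-phenylbis(trifluoromethanesulfonimide), O=S(=O)(N(c1ccccc1)S(=O)(=O)C(F)(F)F)C(F)(F)F
Why: Only one α-hydrogen remains, so enolate O-triflation gives a single tetrasubstituted enol triflate and removes the ring stereocentre.

**Step 4**
Reactants: 5, but-3-yn-1-ol
Product: 6, 4-(trimethylsilyl)but-3-yn-1-ol
Conditions: n-BuLi (2.1 equiv), THF, −78 °C; TMSCl (2.2 equiv); then 1 M HCl, rt
Reagents that add atoms: chlorotrimethylsilane, C[Si](C)(C)Cl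
Why: C,O-bis-silylation of the dianion followed by selective acidic cleavage of the labile O–Si bond masks the terminal alkyne.

**Step 5**
Reactants: 6, 4-(trimethylsilyl)but-3-yn-1-ol
Product: 7, (4-iodobut-1-yn-1-yl)trimethylsilane
Conditions: PPh3, imidazole, I2, CH2Cl2, 0 °C
Reagents that add atoms: iodine, II
Why: Appel-type iodination of a primary alcohol.

**Step 6**
Reactants: 4, the enol triflate; 7, the homopropargyl iodide
Product: 8, trimethyl[4-(2,6,6-trimethylcyclohex-1-en-1-yl)but-1-yn-1-yl]silane
Conditions: 7, Zn dust, LiCl, THF, 40 °C; then 4, Pd(dppf)Cl2 (5 mol %), THF/NMP, 60 °C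
Reagents that add atoms: none
Why: Negishi sp2–sp3 cross-coupling of a homopropargylzinc with the alkenyl triflate; the wide-bite-angle dppf ligand suppresses β-hydride elimination.

**Step 7**
Reactants: 8, the silyl alkyne
Product: 9, 2-(but-3-yn-1-yl)-1,3,3-trimethylcyclohex-1-ene
Conditions: K2CO3, MeOH, rt
Reagents that add atoms: none
Why: Methanolysis of the alkynyl C–Si bond liberates the terminal alkyne.

**Step 8**
Reactants: 9, the terminal alkyne
Product: 10, 2-[(3E)-4-iodo-3-methylbut-3-en-1-yl]-1,3,3-trimethylcyclohex-1-ene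
Conditions: Me3Al (2 equiv), Cp2ZrCl2 (0.25 equiv), CH2Cl2, 0 °C → rt; then I2, THF, −30 → 0 °C
Reagents that add atoms: trimethylaluminium, C[Al](C)C; iodine, II
Why: Negishi Zr-catalysed methylalumination is a syn addition with Al at the terminal carbon, and iodinolysis with retention gives the E trisubstituted vinyl iodide; the tetrasubstituted ring alkene is inert.

## Right fragment (dienyl Weinreb amide 17)

**Step 9**
Reactants: 11, prop-2-yn-1-ol; 12, vinylmagnesium bromide
Product: 13, (2Z)-2-(iodomethylidene)but-3-en-1-ol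
Conditions: 12 (3 equiv), CuI (10 mol %), THF, −20 °C → rt; then I2, −40 → 0 °C
Reagents that add atoms: iodine, II
Why: Alkoxide-directed anti-carbomagnesiation (Duboudin/Fallis) puts vinyl on C2 and Mg on C3 in a five-membered oxamagnesacycle, so iodine ends up cis to CH2OH (Z).

**Step 10**
Reactants: 13, the iododienol
Product: 14, (1Z)-2-[(1-ethoxyethoxy)methyl]-1-iodobuta-1,3-diene
Conditions: ethyl vinyl ether, PPTS (5 mol %), CH2Cl2, 0 °C → rt
Reagents that add atoms: ethyl vinyl ether, C=COCC
Why: Acid-catalysed acetalisation; an acetal rather than a silyl ether avoids 1,4 O→C silyl migration in the cis-vinyl metal of step 11.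

**Step 11**
Reactants: 14, the EE-protected iododiene; 15, methyl (2R)-oxirane-2-carboxylate (methyl (R)-glycidate)
Product: 16, methyl (2R,4Z)-5-[(1-ethoxyethoxy)methyl]-2-hydroxyhepta-4,6-dienoate
Conditions: t-BuLi (2 equiv), Et2O, −78 °C; MgBr2·OEt2; CuI (15 mol %), then 15, THF, −40 → −20 °C
Reagents that add atoms: none
Why: I/Li exchange and transmetalation proceed with retention, and Cu-catalysed SN2 epoxide opening occurs at the CH2 terminus, so the chiral-pool stereocentre is untouched (2R) and the Z geometry is kept.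

**Step 12**
Reactants: 16, the α-hydroxy ester
Product: 17, (2R,4Z)-5-[(1-ethoxyethoxy)methyl]-2-hydroxy-N-methoxy-N-methylhepta-4,6-dienamide
Conditions: MeNH(OMe)·HCl (3 equiv), i-PrMgCl (6.5 equiv), THF, −20 → 0 °C
Reagents that add atoms: N,O-dimethylhydroxylamine hydrochloride, CNOC.Cl
Why: Magnesium-amide aminolysis of the ester (Weinreb amidation); the α-carbinol is present as its alkoxide and is not epimerised.

## Fragment union and endgame

**Step 13**
Reactants: 17, the dienyl Weinreb amide (1.3 equiv); 10, the vinyl iodide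
Product: 18, (2R,4Z,8E)-5-[(1-ethoxyethoxy)methyl]-2-hydroxy-N-methoxy-N,9-dimethyl-11-(2,6,6-trimethylcyclohex-1-en-1-yl)undeca-4,8-dienamide
Conditions: 17, 9-BBN (2.2 equiv per 17; one is consumed by OH), THF, 0 °C → rt; then 10, Pd(dppf)Cl2 (8 mol %), AsPh3, Cs2CO3, DMF/H2O, rt
Reagents that add atoms: none
Why: 9-BBN hydroborates only the monosubstituted vinyl terminus (anti-Markovnikov), and B-alkyl Suzuki–Miyaura coupling with the vinyl iodide retains both alkene geometries; the α-hydroxy amide is not base-labile.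

**Step 14**
Reactants: 18, the coupled Weinreb amide
Product: 19, (3R,5Z,9E)-1-(1-ethoxyethoxy)-6-[(1-ethoxyethoxy)methyl]-3-hydroxy-10-methyl-12-(2,6,6-trimethylcyclohex-1-en-1-yl)dodeca-5,9-dien-2-one
Conditions: Bu3SnCH2OCH(CH3)OEt (4 equiv), n-BuLi (3.8 equiv), THF, −78 °C; then 18, −78 °C; NH4Cl (aq)
Reagents that add atoms: tributyl[(1-ethoxyethoxy)methyl]stannane, CCCC[Sn](CCCC)(CCCC)COC(C)OCC
Why: Still's α-alkoxymethyllithium (Sn–Li exchange) adds once to the Weinreb amide through the chelated tetrahedral intermediate, giving the α-ketol after a cold neutral quench.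

**Step 15**
Reactants: 19, the α-hydroxy ketone
Product: 20, (5R)-5-[(2Z,6E)-3-[(1-ethoxyethoxy)methyl]-7-methyl-9-(2,6,6-trimethylcyclohex-1-en-1-yl)nona-2,6-dien-1-yl]-4-[(1-ethoxyethoxy)methyl]furan-2(5H)-one
Conditions: Ph3P=C=C=O (1.5 equiv), toluene, 80 °C
Reagents that add atoms: (triphenylphosphoranylidene)ketene (Bestmann ylide), O=C=C=P(c1ccccc1)(c1ccccc1)c1ccccc1
Why: The secondary OH adds to the ketene ylide and the resulting ester ylide undergoes intramolecular Wittig olefination of the adjacent ketone; the C–O bond at the stereocentre is never broken, so R is retained.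

**Step 16**
Reactants: 20, the bis-EE butenolide
Product: 21, (5R)-4-(hydroxymethyl)-5-[(2Z,6E)-3-(hydroxymethyl)-7-methyl-9-(2,6,6-trimethylcyclohex-1-en-1-yl)nona-2,6-dien-1-yl]furan-2(5H)-one, (6Z)-neomanoalide
Conditions: PPTS (0.2 equiv), MeOH, rt
Reagents that add atoms: none
Why: Mild acid-catalysed transacetalisation removes both EE groups without touching the lactone, the alkenes or the acidic C5–H.

## Compound list

1 | 2-methylcyclohexanone | CC1CCCCC1=O | starting material
2 | 2,6-dimethylcyclohexanone | CC1CCCC(C)C1=O | intermediate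
3 | 2,2,6-trimethylcyclohexanone | CC1CCCC(C)(C)C1=O | intermediate
4 | 2,6,6-trimethylcyclohex-1-en-1-yl triflate | CC1=C(OS(=O)(=O)C(F)(F)F)C(C)(C)CCC1 | intermediate
5 | but-3-yn-1-ol | C#CCCO | starting material
6 | 4-(trimethylsilyl)but-3-yn-1-ol | C[Si](C)(C)C#CCCO | intermediate
7 | (4-iodobut-1-yn-1-yl)trimethylsilane | C[Si](C)(C)C#CCCI | intermediate
8 | trimethyl[4-(2,6,6-trimethylcyclohex-1-en-1-yl)but-1-yn-1-yl]silane | CC1=C(CCC#C[Si](C)(C)C)C(C)(C)CCC1 | intermediate
9 | 2-(but-3-yn-1-yl)-1,3,3-trimethylcyclohex-1-ene | CC1=C(CCC#C)C(C)(C)CCC1 | intermediate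
10 | 2-[(3E)-4-iodo-3-methylbut-3-en-1-yl]-1,3,3-trimethylcyclohex-1-ene | CC1=C(CC/C(C)=C/I)C(C)(C)CCC1 | intermediate
11 | prop-2-yn-1-ol | C#CCO | starting material
12 | vinylmagnesium bromide | C=C[Mg]Br | starting material
13 | (2Z)-2-(iodomethylidene)but-3-en-1-ol | C=C/C(=C/I)CO | intermediate
14 | (1Z)-2-[(1-ethoxyethoxy)methyl]-1-iodobuta-1,3-diene | C=C/C(=C/I)COC(C)OCC | intermediate
15 | methyl (2R)-oxirane-2-carboxylate | COC(=O)[C@H]1CO1 | starting material
16 | methyl (2R,4Z)-5-[(1-ethoxyethoxy)methyl]-2-hydroxyhepta-4,6-dienoate | C=C/C(=C/C[C@@H](O)C(=O)OC)COC(C)OCC | intermediate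
17 | (2R,4Z)-5-[(1-ethoxyethoxy)methyl]-2-hydroxy-N-methoxy-N-methylhepta-4,6-dienamide | C=C/C(=C/C[C@@H](O)C(=O)N(C)OC)COC(C)OCC | intermediate
18 | coupled (2R,4Z,8E) Weinreb amide | CC1=C(CC/C(C)=C/CC/C(=C/C[C@@H](O)C(=O)N(C)OC)COC(C)OCC)C(C)(C)CCC1 | intermediate
19 | (3R,5Z,9E) α-hydroxy ketone | CC1=C(CC/C(C)=C/CC/C(=C/C[C@@H](O)C(=O)COC(C)OCC)COC(C)OCC)C(C)(C)CCC1 | intermediate
20 | (5R) bis-EE butenolide | CC1=C(CC/C(C)=C/CC/C(=C/C[C@H]2OC(=O)C=C2COC(C)OCC)COC(C)OCC)C(C)(C)CCC1 | intermediate
21 | (6Z)-neomanoalide | CC1=C(CC/C(C)=C/CC/C(=C/C[C@H]2OC(=O)C=C2CO)CO)C(C)(C)CCC1 | target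

## Step count

Total steps: 16.
Longest linear sequence: 10 (steps 1, 2, 3, 6, 7, 8, 13, 14, 15, 16).

## Steps most likely to fail, with fallbacks

1. **Step 13** (diene hydroboration and B-alkyl Suzuki with a free OH and Weinreb amide present). Fallback: reverse the polarity and use a Negishi union. Trap the alkenylalanate from 9 with oxirane and convert the homoallylic alcohol to the iodide and then the alkylzinc. Couple this with an (E)-2-iodoallyl ether partner made by acetylide opening of 15 followed by Pd-catalysed syn-hydrostannation/iodination.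
2. **Step 6** (sp3 coupling onto the hindered triflate). Fallback: abandon the cross-coupling and add the organocerium derived from 7 to ketone 3, then dehydrate the tertiary alcohol (Burgess reagent); the only endocyclic elimination possible gives the required tetrasubstituted alkene. Alternatively, carbonylate 4, reduce and brominate to β-cyclogeranyl bromide, and alkylate lithiated 1-(trimethylsilyl)propyne.
3. **Step 15** (butenolide closure on an epimerisable α-ketol). Fallback: build the lactone by ring-closing metathesis instead. Methylenate the ketone of 19 (OH temporarily silylated), acryloylate the C3 hydroxyl, and close with Grubbs II; the trisubstituted and tetrasubstituted alkenes elsewhere are unreactive.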